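**Retrosynthetic overview**
1. Target 12 ⇐ 11 by removal of a 12‑O‑benzoyl group; 11 ⇐ 9 by allylic bromination/acetolysis at C7 (last C–O bond, 7α).
2. 9 ⇐ abietane quinone acid 6: the quinone C11=O takes a hydrogen from the C20 methyl, C9 shifts from C10 to C20 (ring B 6→7), and the 19‑CO2H traps the C10 cation as the 19,10‑lactone. This is the abietane→icetexane rearrangement with carboxylate capture, triggered by light, without prior C20 oxidation.
3. 6 ⇐ lambertic acid 3 by ortho‑benzoyloxylation and Teuber oxidation; 3 ⇐ (+)‑podocarpic acid 1 + 2‑propanol 2 (Friedel–Crafts).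
4. Ring order: rings A, B, C and C4/C5 come intact from 1; ring B is enlarged and the γ‑lactone closed in one step (step 4, sets C10); C7 is set last.

Assumption: (+)‑podocarpic acid (natural 4β‑CO2H, 5α‑H, 10β‑CH3 series) is taken as a cheap commercial starting material.

**Step 1**
Reactants: 1 (+)-podocarpic acid; 2 2-propanol
Product: 3 lambertic acid (12-hydroxyabieta-8,11,13-trien-19-oic acid)
Conditions: i‑PrOH (3 equiv), TfOH (0.2 equiv), ClCH2CH2Cl, 60 °C
Reagents that add atoms: 2-propanol CC(C)O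
Why: Friedel–Crafts alkylation ortho to the phenol; C13 is the open ortho position, C11 is shielded by the C1/C10 bay, and the hindered axial acid is not esterified; no stereocentre is touched.

**Step 2**
Reactants: 3 lambertic acid
Product: 5 12-benzoyloxy-11-hydroxyabieta-8,11,13-trien-19-oic acid, via 11-benzoyloxy-12-hydroxy isomer 4 (not isolated)
Conditions: (BzO)2 (1.1 equiv), CHCl3, reflux, dark; then Et3N (cat.), rt
Reagents that add atoms: dibenzoyl peroxide O=C(OOC(=O)c1ccccc1)c1ccccc1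
Why: ortho‑benzoyloxylation of a phenol by a diacyl peroxide (ionic O‑transfer through a cyclic transition state) can only reach C11, and the benzoyl group then migrates from the bay oxygen O‑11 to the less hindered O‑12 (catechol monoester acyl migration), which frees 11‑OH and protects O‑12.

**Step 3**
Reactants: 5 12-benzoyloxy-11-hydroxyabieta-8,11,13-trien-19-oic acid
Product: 6 12-benzoyloxy-11,14-dioxoabieta-8,12-dien-19-oic acid
Conditions: Fremy's salt (2.5 equiv), KH2PO4 buffer, acetone–H2O, rt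
Reagents that add atoms: potassium nitrosodisulfonate (Fremy's salt) [K+].[K+].[O]N(S(=O)(=O)[O-])S(=O)(=O)[O-]
Why: Teuber oxidation of a phenol with a free para C–H (C14 is para to 11‑OH) gives the 11,14‑p‑quinone; the benzoate and the acid are inert, and any 11‑O‑benzoyl isomer equilibrates in the buffer and drains through the 11‑OH form.

**Step 4**
Reactants: 6 12-benzoyloxy-11,14-dioxoabieta-8,12-dien-19-oic acid
Product: 9 12-O-benzoyl-6,7-dihydroicetexone, via spirocyclopropyl dienone 7 (not isolated), via hydroquinone lactone 8 (not isolated)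
Conditions: hν (365–405 nm LED), degassed MeCN–AcOH (9:1), 20 °C; then DDQ (1.0 equiv), rt, dark
Reagents that add atoms: none
Why: Proposed new method: the triplet quinone C11=O abstracts a γ‑hydrogen from the axial C20 methyl (1,5‑HAT; the competing H‑1β abstraction gives a radical in the nodal plane that can only return the hydrogen), the C20 radical closes on C9 to spirodienone 7, and acid‑assisted opening of the C9–C10 bond (1,2‑aryl shift, 9(10→20)abeo) gives the tertiary C10 cation, which the axial 19‑CO2H sitting on the β face above C10 traps as the γ‑lactone, so C10 is set by the tether (O β, trans to H‑5α) and DDQ returns hydroquinone 8 to the quinone; the closest known reaction is the photorearrangement of 2‑tert‑butyl‑1,4‑benzoquinones to 2‑(2‑acyloxy‑ or 2‑alkoxy‑2‑methylpropyl)hydroquinones through the same spirocyclopropyl dienone.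

**Step 5**
Reactants: 9 12-O-benzoyl-6,7-dihydroicetexone
Product: 11 7α-acetoxy-12-O-benzoyl-6,7-dihydroicetexone, via 7-bromide 10 (not isolated)
Conditions: NBS (1.05 equiv), AIBN (cat.), PhCF3, 80 °C; then AgOAc (1.5 equiv), AcOH, rt, dark
Reagents that add atoms: silver acetate CC(=O)[O-].[Ag+] (acetate of 11); N-bromosuccinimide O=C1CCC(=O)N1Br (bromine of intermediate 10 only)
Why: Wohl–Ziegler bromination at the quinone‑allylic C7 methylene (C20 is neopentylic and β to the lactone oxygen, the isopropyl C–H lies in the ring plane, the enol oxygen is masked) followed by silver‑assisted SN1 acetolysis; acetate enters pseudo‑axially from the α face, because the β face is covered by axial H‑6β and the C10–O bridge and a 7β‑acetate would clash with the peri C14=O, which sets 7α from either bromide epimer.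

**Step 6**
Reactants: 11 7α-acetoxy-12-O-benzoyl-6,7-dihydroicetexone
Product: 12 7α-acetoxy-6,7-dihydroicetexone
Conditions: NH3 (2 equiv, 0.5 M in dioxane), THF, −20 °C; citric acid work-up
Reagents that add atoms: none
Why: the 2‑acyloxyquinone is a vinylogous mixed anhydride, so aminolysis of this active ester is fast at −20 °C while the secondary alkyl acetate and the bridged tertiary lactone survive; no stereocentre is touched and the product is kept at the quinone level, where the 7‑acetate is stable.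

**Compound list**
1 | (+)-podocarpic acid (4β‑CO2H, 5α‑H, 10β‑CH3) | C[C@]12CCC[C@](C)(C(=O)O)[C@@H]1CCc3ccc(O)cc23 | starting material
2 | 2-propanol | CC(C)O | starting material
3 | lambertic acid (12-hydroxyabieta-8,11,13-trien-19-oic acid) | C[C@]12CCC[C@](C)(C(=O)O)[C@@H]1CCc3cc(C(C)C)c(O)cc23 | intermediate
4 | 11-benzoyloxy-12-hydroxyabieta-8,11,13-trien-19-oic acid (not isolated) | C[C@]12CCC[C@](C)(C(=O)O)[C@@H]1CCc3cc(C(C)C)c(O)c(OC(=O)c4ccccc4)c23 | intermediate
5 | 12-benzoyloxy-11-hydroxyabieta-8,11,13-trien-19-oic acid | C[C@]12CCC[C@](C)(C(=O)O)[C@@H]1CCc3cc(C(C)C)c(OC(=O)c4ccccc4)c(O)c23 | intermediate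
6 | 12-benzoyloxy-11,14-dioxoabieta-8,12-dien-19-oic acid | C[C@]12CCC[C@](C)(C(=O)O)[C@@H]1CCC3=C2C(=O)C(OC(=O)c4ccccc4)=C(C(C)C)C3=O | intermediate
7 | spirocyclopropyl dienone: 9,20‑cyclo, C20 on the β face, 11‑oxo, 14‑hydroxy‑8(14),12‑diene, 12‑benzoate, 19‑acid (not isolated) | O=C1C(OC(=O)c2ccccc2)=C(C(C)C)C(O)=C3CC[C@H]4[C@@](C)(C(=O)O)CCC[C@@]45C[C@@]135 | intermediate
8 | 12-benzoyloxy-11,14-dihydroxy-9(10→20)abeo-abieta-8,11,13-trien-19,10β-olide, H‑5α (not isolated) | C1C[C@@H]2[C@]3(CCC[C@]2(C)C(=O)O3)Cc2c1c(O)c(C(C)C)c(OC(=O)c4ccccc4)c2O | intermediate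
9 | 12-O-benzoyl-6,7-dihydroicetexone (12-benzoyloxy-11,14-dioxo-9(10→20)abeo-abieta-8,12-dien-19,10β-olide) | C1C[C@@H]2[C@]3(CCC[C@]2(C)C(=O)O3)CC2=C1C(=O)C(C(C)C)=C(OC(=O)c4ccccc4)C2=O | intermediate
10 | 7-bromo-12-O-benzoyl-6,7-dihydroicetexone (7α shown; the 7β epimer converges; not isolated) | Br[C@@H]1C[C@@H]2[C@]3(CCC[C@]2(C)C(=O)O3)CC2=C1C(=O)C(C(C)C)=C(OC(=O)c4ccccc4)C2=O | intermediate
11 | 7α-acetoxy-12-O-benzoyl-6,7-dihydroicetexone | CC(=O)O[C@@H]1C[C@@H]2[C@]3(CCC[C@]2(C)C(=O)O3)CC2=C1C(=O)C(C(C)C)=C(OC(=O)c4ccccc4)C2=O | intermediate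
12 | 7α-acetoxy-6,7-dihydroicetexone | CC(=O)O[C@@H]1C[C@@H]2[C@]3(CCC[C@]2(C)C(=O)O3)CC2=C1C(=O)C(C(C)C)=C(O)C2=O | target

**Totals**
Total steps: 6. Longest linear sequence: 6 (1 → 12).

**Three steps most likely to fail**

Step 4 (photochemical ring expansion/lactonisation). Risks are unproductive hydrogen return, competing abstraction from the isopropyl methyls by C14=O, or loss of a proton from the C10 cation. The fallback sets out from 3 and comes back at 9; it functionalises C20 first by a nitrene delivered from C19 and then runs the aryl shift as a deamination. 3 is acetylated (Ac2O, pyridine) to 12-acetoxyabieta-8,11,13-trien-19-oic acid F1, and DPPA/Et3N gives 12-acetoxyabieta-8,11,13-trien-19-oyl azide F2. Photolysis (300 nm, cyclohexane) inserts the acyl nitrene into the 1,3‑diaxial C20 methyl to give 12-acetoxyabieta-8,11,13-triene-19,20-lactam F3; Curtius isocyanate is the expected by‑product. Nitrosation (NaNO2, Ac2O/AcOH, 0 °C) gives the N-nitroso lactam F4. Warming F4 (toluene, 70 °C) passes through the C20 diazo ester: N2 leaves with 1,2‑shift of aryl C9, and the tethered carboxylate closes on C10 to 12-acetoxy-9(10→20)abeo-abieta-8,11,13-trien-19,10β-olide F5. K2CO3 (cat.)/MeOH frees 12-hydroxy-9(10→20)abeo-abieta-8,11,13-trien-19,10β-olide F6. Benzoyl peroxide as in step 2 gives 12-benzoyloxy-11-hydroxy-9(10→20)abeo-abieta-8,11,13-trien-19,10β-olide F7, and Fremy's salt as in step 3 gives 9.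

Step 5 (C7 versus C20 in the allylic bromination, and elimination to the 6,7‑ene). The fallback sets out from 6 and comes back at 11; it oxidises C7 before the skeleton is rearranged, when C7 is the only quinone‑allylic methylene. 6 with NBS/AIBN gives 7α-bromo-12-benzoyloxy-11,14-dioxoabieta-8,12-dien-19-oic acid F8. AgOAc/AcOH converts it into 7α-acetoxy-12-benzoyloxy-11,14-dioxoabieta-8,12-dien-19-oic acid F9, with acetate entering anti to the axial C20 methyl. Irradiation of F9 as in step 4 gives 7α-acetoxy-12-benzoyloxy-11,14-dihydroxy-9(10→20)abeo-abieta-8,11,13-trien-19,10β-olide F10. F10 is oxidised at once with DDQ to 11, because the benzylic acetate is labile at the hydroquinone level.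

Step 2 (moderate yield and acyl‑migration control in the peroxide benzoyloxylation). The fallback sets out from 3 and comes back at 5; it installs O‑11 by hypervalent‑iodine oxygen transfer and the benzoate by selective acylation. 3 with IBX (DMF, rt; ortho‑selective) gives 11,12-dioxoabieta-8,13-dien-19-oic acid F11. Reduction in the same flask with Na2S2O4 gives 11,12-dihydroxyabieta-8,11,13-trien-19-oic acid F12. BzCl (1.0 equiv), Et3N, CH2Cl2, −20 °C acylates the less hindered O‑12 (an 11‑ester would migrate to O‑12) and gives 5.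

**Further compounds**
F1 | step 4 | 12-acetoxyabieta-8,11,13-trien-19-oic acid | C[C@]12CCC[C@](C)(C(=O)O)[C@@H]1CCc3cc(C(C)C)c(OC(C)=O)cc23
F2 | step 4 | 12-acetoxyabieta-8,11,13-trien-19-oyl azide | C[C@]12CCC[C@](C)(C(=O)N=[N+]=[N-])[C@@H]1CCc3cc(C(C)C)c(OC(C)=O)cc23
F3 | step 4 | 12-acetoxyabieta-8,11,13-triene-19,20-lactam | O=C1NC[C@]23CCC[C@@]1(C)[C@@H]2CCc4cc(C(C)C)c(OC(C)=O)cc34
F4 | step 4 | N-nitroso-12-acetoxyabieta-8,11,13-triene-19,20-lactam | O=C1N(N=O)C[C@]23CCC[C@@]1(C)[C@@H]2CCc4cc(C(C)C)c(OC(C)=O)cc34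
F5 | step 4 | 12-acetoxy-9(10→20)abeo-abieta-8,11,13-trien-19,10β-olide | C1C[C@@H]2[C@]3(CCC[C@]2(C)C(=O)O3)Cc2c1cc(C(C)C)c(OC(C)=O)c2
F6 | step 4 | 12-hydroxy-9(10→20)abeo-abieta-8,11,13-trien-19,10β-olide | C1C[C@@H]2[C@]3(CCC[C@]2(C)C(=O)O3)Cc2c1cc(C(C)C)c(O)c2
F7 | step 4 | 12-benzoyloxy-11-hydroxy-9(10→20)abeo-abieta-8,11,13-trien-19,10β-olide | C1C[C@@H]2[C@]3(CCC[C@]2(C)C(=O)O3)Cc2c1cc(C(C)C)c(OC(=O)c4ccccc4)c2O
F8 | step 5 | 7α-bromo-12-benzoyloxy-11,14-dioxoabieta-8,12-dien-19-oic acid | C[C@]12CCC[C@](C)(C(=O)O)[C@@H]1C[C@@H](Br)C3=C2C(=O)C(OC(=O)c4ccccc4)=C(C(C)C)C3=O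
F9 | step 5 | 7α-acetoxy-12-benzoyloxy-11,14-dioxoabieta-8,12-dien-19-oic acid | C[C@]12CCC[C@](C)(C(=O)O)[C@@H]1C[C@@H](OC(C)=O)C3=C2C(=O)C(OC(=O)c4ccccc4)=C(C(C)C)C3=O
F10 | step 5 | 7α-acetoxy-12-benzoyloxy-11,14-dihydroxy-9(10→20)abeo-abieta-8,11,13-trien-19,10β-olide | CC(=O)O[C@@H]1C[C@@H]2[C@]3(CCC[C@]2(C)C(=O)O3)Cc2c1c(O)c(C(C)C)c(OC(=O)c4ccccc4)c2O
F11 | step 2 | 11,12-dioxoabieta-8,13-dien-19-oic acid | C[C@]12CCC[C@](C)(C(=O)O)[C@@H]1CCC3=C2C(=O)C(=O)C(C(C)C)=C3
F12 | step 2 | 11,12-dihydroxyabieta-8,11,13-trien-19-oic acid | C[C@]12CCC[C@](C)(C(=O)O)[C@@H]1CCc3cc(C(C)C)c(O)c(O)c23
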